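**Retrosynthetic overview**
1. Target ⇐ benzyl/MOM-protected 2-aryl-3-formylbenzofuran; only deprotections remain at the end.
2. Furan ring (the only ring made; both benzene rings are bought) ⇐ acid cyclodehydration of an α-(2-hydroxyaryl)-β-keto acetal: phenol O onto the aryl ketone carbon (O1–C2), acetal carbon becomes CHO.
3. β-Keto acetal ⇐ oxidative 1,2-aryl shift of a 2-(MOM-oxy)chalcone.
4. Key C–C bond (chalcone Cα–Cβ, later C3–CHO) ⇐ Claisen–Schmidt aldol condensation of the ring A aldehyde with the ring B methyl ketone.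
5. Ring A aldehyde ⇐ eugenol (hydroboration, MOM, ortho-lithiation/DMF); ring B ketone ⇐ acetosyringone (mono-demethylation, benzylation).

Assumption: the target has no stereocentre, so the "single enantiomer" is fixed by constitution alone; the racemic stereocentres of intermediates 6, 12, 14 and 15 are all destroyed before the end.

**Step 1**
Reactants: 1 eugenol (4-allyl-2-methoxyphenol)
Product: 3 4-(3-hydroxypropyl)-2-methoxyphenol (dihydroconiferyl alcohol), via bis-boryl adduct 2 (not isolated)
Conditions: 9-BBN (2.3 equiv), THF, 0 °C → rt, 12 h; then 3 M aq NaOH, 30% H2O2, 0 °C → rt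
Reagents that add atoms: 9-BBN, [H]B1C2CCCC1CCC2 (boron and carbon skeleton in 2 only); hydrogen peroxide, OO (hydroxyl oxygen of 3)
Why: Brown hydroboration–oxidation, in which the bulky borane adds boron to the terminal alkene carbon (anti-Markovnikov) while the phenol only consumes one equivalent as a borinate that is hydrolysed in the alkaline peroxide work-up; no stereocentre is formed.

**Step 2**
Reactants: 3 4-(3-hydroxypropyl)-2-methoxyphenol
Product: 4 2-methoxy-1-(methoxymethoxy)-4-[3-(methoxymethoxy)propyl]benzene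
Conditions: MOMCl (3.0 equiv), i-Pr2NEt (4.0 equiv), CH2Cl2, 0 °C → rt
Reagents that add atoms: chloromethyl methyl ether (MOMCl), COCCl
Why: Williamson-type O-alkylation with the reactive α-chloro ether protects both hydroxyls as base-stable MOM acetals, the aryl MOM ether also serving as the directing group for the next step.

**Step 3**
Reactants: 4 2-methoxy-1-(methoxymethoxy)-4-[3-(methoxymethoxy)propyl]benzene
Product: 7 3-methoxy-2-(methoxymethoxy)-5-[3-(methoxymethoxy)propyl]benzaldehyde, via aryllithium 5 (not isolated), via lithium hemiaminal alkoxide 6 (not isolated)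
Conditions: n-BuLi (1.3 equiv), TMEDA (1.3 equiv), THF, −20 → 0 °C, 2 h; DMF (3 equiv), 0 °C → rt; aq NH4Cl
Reagents that add atoms: n-butyllithium, [Li]CCCC (lithium in 5 and 6 only); N,N-dimethylformamide, CN(C)C=O (formyl carbon and oxygen)
Why: Directed ortho-metalation followed by Bouveault-type formylation, regioselective because the aryl OMOM group is a stronger director than OMe and has only one free ortho position.

**Step 4**
Reactants: 8 acetosyringone (1-(4-hydroxy-3,5-dimethoxyphenyl)ethanone)
Product: 10 1-(3,4-dihydroxy-5-methoxyphenyl)ethanone, via chloroaluminium catecholate 9 (not isolated)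
Conditions: AlCl3 (1.2 equiv), pyridine (4.5 equiv), CH2Cl2, reflux, 24 h; then 2 M aq HCl
Reagents that add atoms: aluminium trichloride, Cl[Al](Cl)Cl (aluminium and chlorine in 9 only; the isolated product gains hydrogen alone)
Why: Chelation-controlled aryl methyl ether cleavage (AlCl3–pyridine demethylation), in which the aluminium phenoxide activates only a methoxy group ortho to the free phenol (the two are equivalent by symmetry) and the resulting aluminium catecholate resists a second demethylation.

**Step 5**
Reactants: 10 1-(3,4-dihydroxy-5-methoxyphenyl)ethanone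
Product: 11 1-[3,4-bis(benzyloxy)-5-methoxyphenyl]ethanone
Conditions: BnBr (2.4 equiv), K2CO3 (3 equiv), DMF, 60 °C, N2
Reagents that add atoms: benzyl bromide, BrCc1ccccc1
Why: Williamson ether synthesis, selective for the acidic phenols over the methyl ketone, installing benzyl ethers that survive base, trivalent-iodine oxidation and acid.

**Step 6**
Reactants: 7 3-methoxy-2-(methoxymethoxy)-5-[3-(methoxymethoxy)propyl]benzaldehyde; 11 1-[3,4-bis(benzyloxy)-5-methoxyphenyl]ethanone
Product: 13 (2E)-1-[3,4-bis(benzyloxy)-5-methoxyphenyl]-3-{3-methoxy-2-(methoxymethoxy)-5-[3-(methoxymethoxy)propyl]phenyl}prop-2-en-1-one, via aldol adduct 12 (not isolated)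
Conditions: KOH (50% aq, 5 equiv), EtOH–THF (3:1), rt, 24–48 h
Reagents that add atoms: none
Why: Claisen–Schmidt crossed aldol condensation, clean because only ketone 11 is enolisable and only aldehyde 7 is a good acceptor, with E1cB dehydration of the adduct giving the thermodynamically favoured E-enone (this bond becomes C3–CHO of the target).

**Step 7**
Reactants: 13 the (E)-chalcone
Product: 14 1-[3,4-bis(benzyloxy)-5-methoxyphenyl]-3,3-dimethoxy-2-{3-methoxy-2-(methoxymethoxy)-5-[3-(methoxymethoxy)propyl]phenyl}propan-1-one (racemic)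
Conditions: PhI(OH)OTs (1.3 equiv), MeOH, 3 Å molecular sieves, 0 °C → rt, 2–4 h; then NaHCO3
Reagents that add atoms: methanol, CO (both acetal methoxy groups)
Why: Hypervalent-iodine oxidative rearrangement of a chalcone (1,2-aryl shift), in which methanol adds at the β-carbon, the trivalent iodine binds the α-carbon and its departure as PhI drives migration of the electron-rich ortho-alkoxyaryl ring from Cβ to Cα, methanol capping the migration origin as the dimethyl acetal; the new stereocentre is racemic and is lost in step 9.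

**Step 8**
Reactants: 14 the β-keto dimethyl acetal
Product: 15 [3,4-bis(benzyloxy)-5-methoxyphenyl]{2,7-dimethoxy-5-[3-(methoxymethoxy)propyl]-2,3-dihydro-1-benzofuran-3-yl}methanone (racemic, C2/C3 diastereomer mixture, mainly trans)
Conditions: p-TsOH·H2O (0.15 equiv), MeOH, rt; NaHCO3 quench
Reagents that add atoms: none
Why: Acid-catalysed acetal exchange, in which the labile aryl MOM ether is cleaved selectively over the alkyl MOM ether and the benzyl ethers and the freed phenol closes onto the neighbouring acetal carbon by 5-exo transacetalisation; the two stereocentres are uncontrolled and both vanish in step 9.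

**Step 9**
Reactants: 15 the 3-aroyl-2-methoxy-2,3-dihydrobenzofuran
Product: 16 2-[3,4-bis(benzyloxy)-5-methoxyphenyl]-7-methoxy-5-[3-(methoxymethoxy)propyl]-1-benzofuran-3-carbaldehyde
Conditions: p-TsOH·H2O (1.0 equiv), (CF3)2CHOH, rt
Reagents that add atoms: water, O (hydrate water of p-TsOH·H2O; relays the aldehyde oxygen and is regenerated by the dehydration)
Why: Acid-mediated ring-opening/recyclisation (cyclodehydration), in which the strongly ionising, non-nucleophilic alcohol lets the cyclic acetal reopen so that the phenol adds to the aryl ketone instead, and irreversible dehydration to the aromatic furan plus hydrolysis of the remaining methyl acetal gives the 2-aryl-3-formylbenzofuran rather than the isomeric 3-aroylbenzofuran.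

**Step 10**
Reactants: 16 the MOM-protected 3-formylbenzofuran
Product: 17 2-[3,4-bis(benzyloxy)-5-methoxyphenyl]-5-(3-hydroxypropyl)-7-methoxy-1-benzofuran-3-carbaldehyde
Conditions: 3 M aq HCl–THF (1:2), 50 °C
Reagents that add atoms: none
Why: Acid hydrolysis of the aliphatic MOM acetal, to which the benzyl ethers, the benzofuran and the vinylogous-formate aldehyde are stable.

**Step 11**
Reactants: 17 the bis(benzyl ether)
Product: 18 Mururin C, 2-(3,4-dihydroxy-5-methoxyphenyl)-5-(3-hydroxypropyl)-7-methoxy-1-benzofuran-3-carbaldehyde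
Conditions: H2 (1 atm), 10% Pd/C, EtOAc, rt, stopped at consumption of 17; filtration through Celite
Reagents that add atoms: none
Why: Catalytic hydrogenolysis of the two aryl benzyl ethers over zerovalent palladium on carbon is fast at 1 atm, whereas the aldehyde (deactivated as a vinylogous formate by the furan oxygen) and the tetrasubstituted furan double bond react much more slowly.

**Compound list**
1 | eugenol, 4-allyl-2-methoxyphenol | C=CCc1ccc(O)c(OC)c1 | starting material
2 | 9-[3-(3-methoxy-4-{(9-borabicyclo[3.3.1]nonan-9-yl)oxy}phenyl)propyl]-9-borabicyclo[3.3.1]nonane | COc1cc(CCCB2C3CCCC2CCC3)ccc1OB1C2CCCC1CCC2 | intermediate (not isolated)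
3 | 4-(3-hydroxypropyl)-2-methoxyphenol | COc1cc(CCCO)ccc1O | intermediate
4 | 2-methoxy-1-(methoxymethoxy)-4-[3-(methoxymethoxy)propyl]benzene | COCOCCCc1ccc(OCOC)c(OC)c1 | intermediate
5 | {3-methoxy-2-(methoxymethoxy)-5-[3-(methoxymethoxy)propyl]phenyl}lithium | COCOCCCc1cc([Li])c(OCOC)c(OC)c1 | intermediate (not isolated)
6 | lithium (dimethylamino){3-methoxy-2-(methoxymethoxy)-5-[3-(methoxymethoxy)propyl]phenyl}methanolate (racemic) | COCOCCCc1cc(C(O[Li])N(C)C)c(OCOC)c(OC)c1 | intermediate (not isolated)
7 | 3-methoxy-2-(methoxymethoxy)-5-[3-(methoxymethoxy)propyl]benzaldehyde | COCOCCCc1cc(C=O)c(OCOC)c(OC)c1 | intermediate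
8 | acetosyringone, 1-(4-hydroxy-3,5-dimethoxyphenyl)ethanone | CC(=O)c1cc(OC)c(O)c(OC)c1 | starting material
9 | 1-(2-chloro-7-methoxy-1,3,2-benzodioxaluminol-5-yl)ethanone (pyridine-solvated aluminium catecholate) | CC(=O)c1cc(OC)c2O[Al](Cl)Oc2c1 | intermediate (not isolated)
10 | 1-(3,4-dihydroxy-5-methoxyphenyl)ethanone | CC(=O)c1cc(O)c(O)c(OC)c1 | intermediate
11 | 1-[3,4-bis(benzyloxy)-5-methoxyphenyl]ethanone | CC(=O)c1cc(OC)c(OCc2ccccc2)c(OCc2ccccc2)c1 | intermediate
12 | 1-[3,4-bis(benzyloxy)-5-methoxyphenyl]-3-hydroxy-3-{3-methoxy-2-(methoxymethoxy)-5-[3-(methoxymethoxy)propyl]phenyl}propan-1-one (racemic) | COCOCCCc1cc(C(O)CC(=O)c2cc(OC)c(OCc3ccccc3)c(OCc3ccccc3)c2)c(OCOC)c(OC)c1 | intermediate (not isolated)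
13 | (2E)-1-[3,4-bis(benzyloxy)-5-methoxyphenyl]-3-{3-methoxy-2-(methoxymethoxy)-5-[3-(methoxymethoxy)propyl]phenyl}prop-2-en-1-one | COCOCCCc1cc(/C=C/C(=O)c2cc(OC)c(OCc3ccccc3)c(OCc3ccccc3)c2)c(OCOC)c(OC)c1 | intermediate
14 | 1-[3,4-bis(benzyloxy)-5-methoxyphenyl]-3,3-dimethoxy-2-{3-methoxy-2-(methoxymethoxy)-5-[3-(methoxymethoxy)propyl]phenyl}propan-1-one (racemic) | COCOCCCc1cc(C(C(OC)OC)C(=O)c2cc(OC)c(OCc3ccccc3)c(OCc3ccccc3)c2)c(OCOC)c(OC)c1 | intermediate
15 | [3,4-bis(benzyloxy)-5-methoxyphenyl]{2,7-dimethoxy-5-[3-(methoxymethoxy)propyl]-2,3-dihydro-1-benzofuran-3-yl}methanone (racemic, diastereomer mixture, mainly trans) | COCOCCCc1cc2C(C(=O)c3cc(OC)c(OCc4ccccc4)c(OCc4ccccc4)c3)C(OC)Oc2c(OC)c1 | intermediate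
16 | 2-[3,4-bis(benzyloxy)-5-methoxyphenyl]-7-methoxy-5-[3-(methoxymethoxy)propyl]-1-benzofuran-3-carbaldehyde | COCOCCCc1cc2c(C=O)c(-c3cc(OC)c(OCc4ccccc4)c(OCc4ccccc4)c3)oc2c(OC)c1 | intermediate
17 | 2-[3,4-bis(benzyloxy)-5-methoxyphenyl]-5-(3-hydroxypropyl)-7-methoxy-1-benzofuran-3-carbaldehyde | OCCCc1cc2c(C=O)c(-c3cc(OC)c(OCc4ccccc4)c(OCc4ccccc4)c3)oc2c(OC)c1 | intermediate
18 | Mururin C, 2-(3,4-dihydroxy-5-methoxyphenyl)-5-(3-hydroxypropyl)-7-methoxy-1-benzofuran-3-carbaldehyde (achiral) | COc1cc(-c2oc3c(OC)cc(CCCO)cc3c2C=O)cc(O)c1O | target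

**Totals and risks**
Total step count: 11. Longest linear sequence: 9 steps (steps 1–3, then 6–11, from eugenol); the ring B branch is steps 4–5.

Most likely to fail, first: step 7. The TsOH set free may strip a MOM ether, after which the liberated phenol would be oxidised, and the 2,3-dioxygenated aryl ring is twisted and may migrate sluggishly. The fallback sets out from 13 and comes back at 15. Weitz–Scheffer epoxidation (30% H2O2, NaOH, MeOH–THF, 0 °C) gives the racemic trans-epoxy ketone F1. BF3·OEt2 (1 equiv, CH2Cl2, −78 → −30 °C, short contact) opens it at the benzylic carbon and the aroyl group shifts (Meinwald-type 1,2-acyl migration) to give the 2-aryl-3-oxopropanal F2, which has the same carbon skeleton as 14. Catalytic p-TsOH·H2O in MeOH at rt then removes the aryl MOM ether and closes the cyclic methyl acetal 15.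

Second: step 9. Loss of methanol from 15 can compete and give the isomeric 3-aroylbenzofuran irreversibly, and the hindered 4-benzyl ether or the alkyl MOM ether may suffer in the acidic medium (early MOM loss only gives 17 ahead of time). The fallback sets out from 14 and comes back at 16. Propane-1,3-dithiol (2.5 equiv) with catalytic p-TsOH·H2O in CH2Cl2 (rt → 40 °C) turns the dimethyl acetal into an acid-stable dithiane and removes the aryl MOM ether. With the aldehyde carbon locked, the phenol can only condense with the aryl ketone, and dehydration gives the 3-(1,3-dithian-2-yl)benzofuran F3. Alkylative hydrolysis (MeI, CaCO3, MeCN–H2O, 45 °C) releases aldehyde 16.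

Third: step 11. Prolonged hydrogenation can reduce the aldehyde to the alcohol or the methyl compound. The fallback sets out from 17 and comes back at 18 without any reductant. BCl3 (5 equiv) with pentamethylbenzene (6 equiv) in CH2Cl2 at −78 °C cleaves both benzyl ethers by Lewis-acid ionisation, the benzyl cations being trapped by the arene; a MeOH quench and aqueous work-up give 18. New compound on its way: none F0.

**Further compounds**
F1 | step 7 | [3,4-bis(benzyloxy)-5-methoxyphenyl](trans-3-{3-methoxy-2-(methoxymethoxy)-5-[3-(methoxymethoxy)propyl]phenyl}oxiran-2-yl)methanone (racemic, one enantiomer drawn) | COCOCCCc1cc([C@H]2O[C@@H]2C(=O)c2cc(OC)c(OCc3ccccc3)c(OCc3ccccc3)c2)c(OCOC)c(OC)c1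
F2 | step 7 | 3-[3,4-bis(benzyloxy)-5-methoxyphenyl]-2-{3-methoxy-2-(methoxymethoxy)-5-[3-(methoxymethoxy)propyl]phenyl}-3-oxopropanal (racemic) | COCOCCCc1cc(C(C=O)C(=O)c2cc(OC)c(OCc3ccccc3)c(OCc3ccccc3)c2)c(OCOC)c(OC)c1
F3 | step 9 | 2-[3,4-bis(benzyloxy)-5-methoxyphenyl]-3-(1,3-dithian-2-yl)-7-methoxy-5-[3-(methoxymethoxy)propyl]-1-benzofuran | COCOCCCc1cc2c(C3SCCCS3)c(-c3cc(OC)c(OCc4ccccc4)c(OCc4ccccc4)c3)oc2c(OC)c1
F0 | step 11 | none | none
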